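**Plan**

- Retrosynthesis, in order: the C20 acetate; the spiro ether O–C13 (oxa-Michael addition of 9α-OH to a 15,16-butenolide made from a 3-furyl ring); C9–C11 (alkyllithium plus 9-ketone); ring B at C7=C8 (aldol condensation); C1–C10 and C4–C5 together (intramolecular Diels–Alder); the ester O6–C19; then the dienophile back to (S)-glyceraldehyde acetonide and pent-1-en-3-one.
- Enabling feature: the γ-lactone C4–C19(=O)–O–C6–C5 is fused to ring A on the C4–C5 bond, so C19(=O)–O–C6 is a ready three-atom tether between a C1=C2–C3=C4 diene (a (2Z)-2-methylpenta-2,4-dienoate) and a C5=C10 dienophile.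
- The trans A/B fusion needs C6 and C20 cis on that alkene, which a preformed ring B cannot give. A temporary 3,6-dihydro-2H-pyran ring O–C7(OMe)–C6–C5=C10–C20 does, and it stores C7 as a masked aldehyde and the C20 oxygen as its ring oxygen; the C9 propanoyl group on C10 activates the alkene.
- Forward order of rings: dihydropyran; ring A and the 19,6-lactone in one step; acetal opened and ring B closed by aldol of C8 on C7; furylethyl side chain; butenolide; spiro oxolane; acetate.
- Stereochemistry: C6 from the chiral pool; C4, C5 and C10 relayed from C6 in the cycloaddition; C8 by equilibration next to the ketone; C9 by equatorial addition; C13 in the reversible spiro ring closure.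

Key step: step 10

Remark: labdane numbering is used throughout (ring A = C1–C5 and C10; ring B = C5–C10; C18 = methyl on C4; C19 = lactone carbonyl on C4; C20 = oxymethylene on C10; C17 = methyl on C8; side chain C11–C16).
Remark: centres that form as mixtures and are erased later (C5 of 6 and 7, C7 of 18, C16 of 26) are drawn without configuration; the acetal carbon C7 of 10, 16 and 17 is drawn as the expected anomer trans to O6, and the cis anomer would converge at 20.
Remark: compounds 1, 5, 11, 12 and 22 are taken as commercially available.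

**Step 1**
Reactants: 1 (S)-2,2-dimethyl-1,3-dioxolane-4-carbaldehyde
Product: 2 (2S)-3,3-dimethoxypropane-1,2-diol
Conditions: TsOH·H2O (cat.), MeOH, rt; Et3N quench
Reagents that add atoms: methanol, CO
Why: Acid-catalysed acetalisation of the aldehyde together with methanolysis of the acetonide (transacetalisation) should give the acyclic dimethyl acetal diol, and the stereocentre (the later C6) is not touched.

**Step 2**
Reactants: 2 (2S)-3,3-dimethoxypropane-1,2-diol
Product: 3 (2S)-3,3-dimethoxy-1,2-bis(triethylsilyloxy)propane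
Conditions: Et3SiCl, imidazole, CH2Cl2, 0 °C to rt
Reagents that add atoms: chlorotriethylsilane, CC[Si](Cl)(CC)CC
Why: Routine silyl ether formation on both hydroxyl groups; no stereocentre is formed.

**Step 3**
Reactants: 3 (2S)-3,3-dimethoxy-1,2-bis(triethylsilyloxy)propane
Product: 4 (2S)-3,3-dimethoxy-2-(triethylsilyloxy)propanal
Conditions: (COCl)2, DMSO, CH2Cl2, −78 to −30 °C; then Et3N
Reagents that add atoms: none
Why: Swern oxidation run on the bis-silyl ether, in which the chlorosulfonium reagent cleaves and oxidises only the primary triethylsilyl ether (a known selective oxidation of primary over secondary silyl ethers), should give the α-silyloxy aldehyde, which is used at once to avoid epimerisation at C6.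

**Step 4**
Reactants: 4 (2S)-3,3-dimethoxy-2-(triethylsilyloxy)propanal; 5 pent-1-en-3-one
Product: 6 (6S)-5-hydroxy-7,7-dimethoxy-4-methylidene-6-(triethylsilyloxy)heptan-3-one (both C5 epimers)
Conditions: DABCO (0.5 equiv), THF, rt
Reagents that add atoms: none
Why: Morita–Baylis–Hillman reaction of an activated α-oxy aldehyde with a vinyl ketone joins C5 to C10; the new carbinol centre forms as a mixture and is erased in step 5, while C6 stays intact.

**Step 5**
Reactants: 6 (6S)-5-hydroxy-7,7-dimethoxy-4-methylidene-6-(triethylsilyloxy)heptan-3-one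
Product: 8 (2E,4S)-5,5-dimethoxy-2-propanoyl-4-(triethylsilyloxy)pent-2-en-1-yl acetate, via secondary acetate 7 (not isolated)
Conditions: Ac2O, DMAP (cat.), pyridine, CH2Cl2, 0 °C; then DABCO, THF, 50 °C
Reagents that add atoms: acetic anhydride, CC(=O)OC(C)=O
Why: Acetylation followed by the DABCO-mediated SN2'–SN2' allylic transposition of a Morita–Baylis–Hillman acetate should give the thermodynamically preferred (E)-trisubstituted primary acetate, in which the bulky C6 substituent lies trans to the acyl group and therefore cis to C20.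

**Step 6**
Reactants: 8 (2E,4S)-5,5-dimethoxy-2-propanoyl-4-(triethylsilyloxy)pent-2-en-1-yl acetate
Product: 10 1-[(5S,6S)-5-hydroxy-6-methoxy-5,6-dihydro-2H-pyran-3-yl]propan-1-one, via diol 9 (not isolated)
Conditions: HCl (cat.), MeOH, rt; then PPTS, toluene, 50 °C with removal of MeOH
Reagents that add atoms: none
Why: Acidic methanolysis removes the silyl ether and the acetate, and intramolecular transacetalisation of the C20 hydroxyl with the dimethyl acetal closes the six-membered ring, which is possible only because C6 and C20 are cis; the anomeric centre C7 settles under thermodynamic control, expected trans to O6 with an axial OMe (anomeric effect).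

**Step 7**
Reactants: 11 acrolein; 12 ethyl 2-(diphenoxyphosphoryl)propanoate
Product: 13 ethyl (2Z)-2-methylpenta-2,4-dienoate
Conditions: NaH, THF, −78 to −20 °C
Reagents that add atoms: none
Why: Horner–Wadsworth–Emmons olefination with a diaryl phosphonate (the Z-selective variant) should give the (2Z)-dienoate, ester and vinyl group cis, through kinetically controlled collapse of the syn adduct.

**Step 8**
Reactants: 13 ethyl (2Z)-2-methylpenta-2,4-dienoate
Product: 14 (2Z)-2-methylpenta-2,4-dienoic acid
Conditions: LiOH, THF/H2O, 0 °C; then aq. HCl to pH 3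
Reagents that add atoms: lithium hydroxide, [Li+].[OH-]
Why: Mild saponification of the ethyl ester at 0 °C should leave the (Z)-geometry unchanged.

**Step 9**
Reactants: 10 1-[(5S,6S)-5-hydroxy-6-methoxy-5,6-dihydro-2H-pyran-3-yl]propan-1-one; 14 (2Z)-2-methylpenta-2,4-dienoic acid
Product: 16 (2S,3S)-2-methoxy-5-propanoyl-3,6-dihydro-2H-pyran-3-yl (2Z)-2-methylpenta-2,4-dienoate, via mixed anhydride 15 (not isolated)
Conditions: 14, 2,4,6-trichlorobenzoyl chloride, Et3N, toluene, rt; then 10, DMAP, rt
Reagents that add atoms: none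
Why: Yamaguchi esterification through the mixed anhydride, the usual way to acylate alcohols with (Z)-2-methylalk-2-enoic (angelic-type) acids without Z to E isomerisation, attaches the diene to O6 with retention at C6.

**Step 10**
Reactants: 16 (2S,3S)-2-methoxy-5-propanoyl-3,6-dihydro-2H-pyran-3-yl (2Z)-2-methylpenta-2,4-dienoate
Product: 17 cycloadduct (4S,5R,6S,7S,10S): ring A cyclohex-2-ene (C1–C5, C10) cis-fused at C4–C5 to the 19,6-γ-lactone and at C5–C10 to the tetrahydropyran O–C7(OMe)–C6–C5–C10–C20; C10 carries the propanoyl group (C9, C8, C17)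
Conditions: toluene (0.01 M), BHT (cat.), 180 °C, sealed tube
Reagents that add atoms: none
Why: Concerted, suprafacial [4+2] cycloaddition of type 1 (intramolecular Diels–Alder reaction of a dienoate ester of a cyclic allylic alcohol, a known way to cyclohexene-fused γ-lactones); the C9 ketone activates the C5=C10 dienophile and the three-atom tether C19(=O)–O–C6 dictates the regiochemistry, C4 to C5 and C1 to C10. Ring A closes as the six-membered cycloaddition ring and the 19,6-lactone as the five-membered tether ring through the new C4–C5 bond, fused cis to the dihydropyran at C5–C6. C5 and C10 are controlled by C6: the pseudoaxial ester oxygen (trans to the anomeric OMe) can deliver the diene only to its own face, and suprafacial addition to an alkene locked in the ring with C6 and C20 cis puts H5 anti to C20, the relation that becomes the trans A/B fusion. C4 is controlled by the diene geometry: with the tether on the inside position of the (Z)-diene only the transition state with the dihydropyran exo and the propanoyl group endo can be reached, which gives the cis-fused lactone with C19 syn and C18 anti to C6. The step therefore needs facial and endo/exo selectivity and a diene that survives heating; the first two are secured by the C6–O tether and the (Z)-geometry, and the last by the carbonyl inside substituent, which carries no hydrogen for a 1,5-hydrogen shift.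

**Step 11**
Reactants: 17 cycloadduct
Product: 20 20-(tert-butyldimethylsilyloxy)-9-oxo-11,12,13,14,15,16-hexanorlabda-2,7-dien-19,6β-olide (4S,5R,6R,10S), via lactol 18 (not isolated), via hydroxy enone 19 (not isolated)
Conditions: 2 M aq. HCl, THF, 60 °C; then t-BuMe2SiCl, DBU, CH2Cl2, rt
Reagents that add atoms: tert-butylchlorodimethylsilane, CC(C)(C)[Si](C)(C)Cl
Why: Acid hydrolysis of the methyl acetal gives the lactol, whose open hydroxy aldehyde undergoes intramolecular aldol condensation with the only enolisable position (C8) of the propanoyl ketone to close ring B as the cyclohexenone without forming a stereocentre; DBU with the silyl chloride then traps the freed C20 hydroxyl and returns any oxa-Michael adduct (C20–O on C7) or translactonised isomer by reversible base-mediated equilibration.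

**Step 12**
Reactants: 20 20-(tert-butyldimethylsilyloxy)-9-oxo-11,12,13,14,15,16-hexanorlabda-2,7-dien-19,6β-olide
Product: 21 20-(tert-butyldimethylsilyloxy)-9-oxo-11,12,13,14,15,16-hexanorlabdan-19,6β-olide (8α-methyl; 4S,5R,6R,8R,10S)
Conditions: H2 (1 atm), 5% Rh on Al2O3, EtOAc, rt; then DBU (cat.), toluene, 40 °C
Reagents that add atoms: none
Why: Heterogeneous hydrogenation saturates the C2=C3 and C7=C8 bonds (rhodium is chosen to limit hydrogenolysis of the allylic C6–O bond), and C8, being α to the ketone, is then equilibrated by DBU to the equatorial 8α-methyl epimer, which avoids 1,3-diaxial contacts with C20 and O6.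

**Step 13**
Reactants: 22 2-(furan-3-yl)ethanol
Product: 23 3-(2-iodoethyl)furan
Conditions: I2, PPh3, imidazole, CH2Cl2, 0 °C
Reagents that add atoms: iodine, II
Why: Appel-type iodination of a primary alcohol through the alkoxyphosphonium salt.

**Step 14**
Reactants: 21 20-(tert-butyldimethylsilyloxy)-9-oxo-11,12,13,14,15,16-hexanorlabdan-19,6β-olide; 23 3-(2-iodoethyl)furan
Product: 25 20-(tert-butyldimethylsilyloxy)-15,16-epoxy-9α-hydroxylabda-13(16),14-dien-19,6β-olide, via organolithium 24 (not isolated)
Conditions: 23, t-BuLi (2 equiv), Et2O, −78 °C; then 21, THF, −78 to −30 °C; H2O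
Reagents that add atoms: none
Why: Iodine–lithium exchange gives the primary alkyllithium, which should add to the hindered C9 ketone along the equatorial trajectory (the usual course for bulky organometallics on cyclohexanones, the axial path being blocked by the syn-axial hydrogens on C5 and C7), placing C11 equatorial (β) and the hydroxyl axial (9α); addition of alkyllithium reagents to 9-oxo-19,6-olides of this type is known chemistry, and the hindered lactone should survive at low temperature.

**Step 15**
Reactants: 25 20-(tert-butyldimethylsilyloxy)-15,16-epoxy-9α-hydroxylabda-13(16),14-dien-19,6β-olide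
Product: 27 20-(tert-butyldimethylsilyloxy)-9α-hydroxylabd-13-ene-19,6β:15,16-diolide, via hydroxybutenolide 26 (not isolated)
Conditions: O2, hν (visible), tetraphenylporphyrin (cat.), i-Pr2NEt, CH2Cl2, −78 °C; then NaBH4, EtOH, 0 °C; aq. citric acid
Reagents that add atoms: dioxygen, O=O
Why: Singlet-oxygen [4+2] photooxygenation of the 3-substituted furan in the presence of a hindered amine, which deprotonates the endoperoxide at the less hindered C15–H, should give the γ-hydroxybutenolide with the carbonyl at C15, and NaBH4 reduction of its open aldehyde form with relactonisation on acidification gives the 15,16-butenolide.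

**Step 16**
Reactants: 27 20-(tert-butyldimethylsilyloxy)-9α-hydroxylabd-13-ene-19,6β:15,16-diolide
Product: 28 (13R)-20-(tert-butyldimethylsilyloxy)-9α,13-epoxylabdane-19,6β:15,16-diolide
Conditions: DBU, toluene, 50 °C
Reagents that add atoms: none
Why: Base-mediated intramolecular oxa-Michael addition (5-exo-trig) of the tertiary 9α-hydroxyl to C13 of the butenolide closes the spiro oxolane and creates C13; the addition is reversible and the substrate offers little facial bias, so the two spiro epimers should equilibrate, the required 13R epimer (C14 on the C10 side of the oxolane) is separated, and material of the other configuration is returned to the same conditions.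

**Step 17**
Reactants: 28 (13R)-20-(tert-butyldimethylsilyloxy)-9α,13-epoxylabdane-19,6β:15,16-diolide
Product: 30 (13R)-20-acetoxy-9α,13-epoxylabdane-19,6β:15,16-diolide (CNP0196936.1), via alcohol 29 (not isolated)
Conditions: HF·pyridine, THF, 0 °C to rt; then pyridine, Ac2O, DMAP (cat.), rt
Reagents that add atoms: acetic anhydride, CC(=O)OC(C)=O
Why: Desilylation with fluoride under acidic, non-equilibrating conditions (no retro-Michael at C13) followed by acetylation of the primary C20 alcohol in the same pot should give the target.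

**Compound list**

1 | (S)-2,2-dimethyl-1,3-dioxolane-4-carbaldehyde | O=C[C@@H]1COC(C)(C)O1 | starting material
2 | (2S)-3,3-dimethoxypropane-1,2-diol | OC[C@H](O)C(OC)OC | intermediate
3 | (2S)-3,3-dimethoxy-1,2-bis(triethylsilyloxy)propane | CC[Si](CC)(CC)OC[C@H](O[Si](CC)(CC)CC)C(OC)OC | intermediate
4 | (2S)-3,3-dimethoxy-2-(triethylsilyloxy)propanal | CC[Si](CC)(CC)O[C@H](C(OC)OC)C=O | intermediate
5 | pent-1-en-3-one | CCC(=O)C=C | starting material
6 | (6S)-5-hydroxy-7,7-dimethoxy-4-methylidene-6-(triethylsilyloxy)heptan-3-one (both C5 epimers) | CCC(=O)C(=C)C(O)[C@H](O[Si](CC)(CC)CC)C(OC)OC | intermediate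
7 | (6S)-7,7-dimethoxy-4-methylidene-3-oxo-6-(triethylsilyloxy)heptan-5-yl acetate (both C5 epimers) | CCC(=O)C(=C)C(OC(C)=O)[C@H](O[Si](CC)(CC)CC)C(OC)OC | intermediate
8 | (2E,4S)-5,5-dimethoxy-2-propanoyl-4-(triethylsilyloxy)pent-2-en-1-yl acetate | CCC(=O)/C(COC(C)=O)=C/[C@H](O[Si](CC)(CC)CC)C(OC)OC | intermediate
9 | (4E,6S)-6-hydroxy-4-(hydroxymethyl)-7,7-dimethoxyhept-4-en-3-one | CCC(=O)/C(CO)=C/[C@H](O)C(OC)OC | intermediate
10 | 1-[(5S,6S)-5-hydroxy-6-methoxy-5,6-dihydro-2H-pyran-3-yl]propan-1-one | CCC(=O)C1=C[C@H](O)[C@@H](OC)OC1 | intermediate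
11 | acrolein | C=CC=O | starting material
12 | ethyl 2-(diphenoxyphosphoryl)propanoate | CCOC(=O)C(C)P(=O)(Oc1ccccc1)Oc1ccccc1 | starting material
13 | ethyl (2Z)-2-methylpenta-2,4-dienoate | CCOC(=O)/C(C)=C\C=C | intermediate
14 | (2Z)-2-methylpenta-2,4-dienoic acid | OC(=O)/C(C)=C\C=C | intermediate
15 | (2Z)-2-methylpenta-2,4-dienoic 2,4,6-trichlorobenzoic anhydride | O=C(OC(=O)/C(C)=C\C=C)c1c(Cl)cc(Cl)cc1Cl | intermediate
16 | (2S,3S)-2-methoxy-5-propanoyl-3,6-dihydro-2H-pyran-3-yl (2Z)-2-methylpenta-2,4-dienoate | CCC(=O)C1=C[C@H](OC(=O)/C(C)=C\C=C)[C@@H](OC)OC1 | intermediate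
17 | cycloadduct (4S,5R,6S,7S,10S): ring A cyclohex-2-ene, 19,6-lactone, 7-methoxy-7,20-epoxy bridge, 10-propanoyl | CCC(=O)[C@@]12CC=C[C@]3(C)C(=O)O[C@@H]([C@@H]31)[C@@H](OC)OC2 | intermediate
18 | C7 lactol corresponding to 17 (both anomers) | CCC(=O)[C@@]12CC=C[C@]3(C)C(=O)O[C@@H]([C@@H]31)C(O)OC2 | intermediate
19 | 20-hydroxy-9-oxo-11,12,13,14,15,16-hexanorlabda-2,7-dien-19,6β-olide | OC[C@@]12CC=C[C@]3(C)C(=O)O[C@H](C=C(C)C1=O)[C@H]23 | intermediate
20 | 20-(tert-butyldimethylsilyloxy)-9-oxo-11,12,13,14,15,16-hexanorlabda-2,7-dien-19,6β-olide | CC(C)(C)[Si](C)(C)OC[C@@]12CC=C[C@]3(C)C(=O)O[C@H](C=C(C)C1=O)[C@H]23 | intermediate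
21 | 20-(tert-butyldimethylsilyloxy)-9-oxo-11,12,13,14,15,16-hexanorlabdan-19,6β-olide (8α-methyl) | CC(C)(C)[Si](C)(C)OC[C@@]12CCC[C@]3(C)C(=O)O[C@H](C[C@@H](C)C1=O)[C@H]23 | intermediate
22 | 2-(furan-3-yl)ethanol | OCCc1ccoc1 | starting material
23 | 3-(2-iodoethyl)furan | ICCc1ccoc1 | intermediate
24 | 2-(furan-3-yl)ethyllithium | [Li]CCc1ccoc1 | intermediate
25 | 20-(tert-butyldimethylsilyloxy)-15,16-epoxy-9α-hydroxylabda-13(16),14-dien-19,6β-olide | CC(C)(C)[Si](C)(C)OC[C@@]12CCC[C@]3(C)C(=O)O[C@H](C[C@@H](C)[C@]1(O)CCc1ccoc1)[C@H]23 | intermediate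
26 | 20-(tert-butyldimethylsilyloxy)-9α,16-dihydroxylabd-13-ene-19,6β:15,16-diolide (both C16 epimers) | CC(C)(C)[Si](C)(C)OC[C@@]12CCC[C@]3(C)C(=O)O[C@H](C[C@@H](C)[C@]1(O)CCC1=CC(=O)OC1O)[C@H]23 | intermediate
27 | 20-(tert-butyldimethylsilyloxy)-9α-hydroxylabd-13-ene-19,6β:15,16-diolide | CC(C)(C)[Si](C)(C)OC[C@@]12CCC[C@]3(C)C(=O)O[C@H](C[C@@H](C)[C@]1(O)CCC1=CC(=O)OC1)[C@H]23 | intermediate
28 | (13R)-20-(tert-butyldimethylsilyloxy)-9α,13-epoxylabdane-19,6β:15,16-diolide | CC(C)(C)[Si](C)(C)OC[C@@]12CCC[C@]3(C)C(=O)O[C@H](C[C@@H](C)[C@]14CC[C@@]1(COC(=O)C1)O4)[C@H]23 | intermediate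
29 | (13R)-20-hydroxy-9α,13-epoxylabdane-19,6β:15,16-diolide | OC[C@@]12CCC[C@]3(C)C(=O)O[C@H](C[C@@H](C)[C@]14CC[C@@]1(COC(=O)C1)O4)[C@H]23 | intermediate
30 | (13R)-20-acetoxy-9α,13-epoxylabdane-19,6β:15,16-diolide (CNP0196936.1; 4S,5R,6R,8R,9R,10S,13R) | CC(=O)OC[C@@]12CCC[C@]3(C)C(=O)O[C@H](C[C@@H](C)[C@]14CC[C@@]1(COC(=O)C1)O4)[C@H]23 | target

**Step count**

Total: 17 steps. Longest linear sequence: 14 steps (steps 1–6, 9–12, 14–17).

**Steps most likely to fail**

Step 10. The electron-poor (Z)-dienoate and the trisubstituted ring enone may react too slowly, so that polymerisation of the diene or thermal loss of methanol or of the allylic ester overtakes the cycloaddition. The fallback changes the tether to an ether (normal electron demand, no ester conformational penalty) and oxidises C19 afterwards; it sets out from 13 and 10 and returns at 21. Ester 13 is reduced with i-Bu2AlH to (2Z)-2-methylpenta-2,4-dien-1-ol F1, which CBr4 and PPh3 convert into (2Z)-1-bromo-2-methylpenta-2,4-diene F2. Alcohol 10 is alkylated with F2 under neutral conditions (Ag2O) to the dienyl ether F3, whose intramolecular Diels–Alder reaction has the same topology and should give the oxolane-fused cycloadduct F4. The conditions of step 11 take F4 through the lactol F5 and the hydroxy enone F6 to the silyl ether F7, and those of step 12 give the saturated ketone F8. Oxidation of the C19 methylene next to the ether oxygen with RuCl3 (cat.) and NaIO4 then gives lactone 21.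

Step 14. Attack along the axial path (giving the 9-epimer) or enolisation of the hindered ketone may compete with the equatorial addition. The fallback builds the C9–O bond by epoxidation and forms C11–C12 instead of C9–C11; it sets out from 21 and returns at 25. Ketone 21 is methylenated (Zn, CH2Br2, TiCl4) to the exocyclic alkene F9, and mCPBA, which should attack the face anti to the axial C20 group, gives the 9α,11-epoxide F10. Opening at the primary carbon C11 with (furan-3-ylmethyl)magnesium chloride F11 (from commercial 3-(chloromethyl)furan and Mg) under CuI catalysis gives alcohol 25.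

Step 16. Poor facial selectivity at C13 is likely, because the two spiro epimers differ little in energy and the separation with recycling may be inefficient. The fallback makes C13 non-stereogenic first and sets it by reagent control; it sets out from 21 and returns at 28. Commercial but-3-enylmagnesium bromide adds to 21 to give the homoallyl carbinol F12. Iodoetherification (I2, NaHCO3) gives the iodomethyl oxolane F13, and elimination with t-BuOK gives the exocyclic enol ether F14. Its [2+2] cycloaddition with dichloroketene F15 (from Cl3CCOCl and Zn–Cu couple) gives the dichlorocyclobutanone F16, and Zn in AcOH gives the spiro cyclobutanone F17, in which C13 carries two identical CH2C(=O) arms. A desymmetrising Baeyer–Villiger oxidation under catalyst control (a chiral BINOL-derived phosphoric acid with aq. H2O2, or Sc(OTf)3 with a chiral N,N'-dioxide ligand and mCPBA; the catalyst antipode is chosen in a trial) then inserts oxygen on the C8-side methylene to give 28.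

**Further compounds**

F1 | step 10 | (2Z)-2-methylpenta-2,4-dien-1-ol | OC/C(C)=C\C=C
F2 | step 10 | (2Z)-1-bromo-2-methylpenta-2,4-diene | BrC/C(C)=C\C=C
F3 | step 10 | 1-[(5S,6S)-6-methoxy-5-{[(2Z)-2-methylpenta-2,4-dien-1-yl]oxy}-5,6-dihydro-2H-pyran-3-yl]propan-1-one | CCC(=O)C1=C[C@H](OC/C(C)=C\C=C)[C@@H](OC)OC1
F4 | step 10 | cycloadduct as 17 with a 19,6-ether (oxolane) in place of the lactone | CCC(=O)[C@@]12CC=C[C@]3(C)CO[C@@H]([C@@H]31)[C@@H](OC)OC2
F5 | step 10 | C7 lactol corresponding to F4 (both anomers) | CCC(=O)[C@@]12CC=C[C@]3(C)CO[C@@H]([C@@H]31)C(O)OC2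
F6 | step 10 | 19,6β-epoxy-20-hydroxy-11,12,13,14,15,16-hexanorlabda-2,7-dien-9-one | OC[C@@]12CC=C[C@]3(C)CO[C@H](C=C(C)C1=O)[C@H]23
F7 | step 10 | 20-(tert-butyldimethylsilyloxy)-19,6β-epoxy-11,12,13,14,15,16-hexanorlabda-2,7-dien-9-one | CC(C)(C)[Si](C)(C)OC[C@@]12CC=C[C@]3(C)CO[C@H](C=C(C)C1=O)[C@H]23
F8 | step 10 | 20-(tert-butyldimethylsilyloxy)-19,6β-epoxy-11,12,13,14,15,16-hexanorlabdan-9-one (8α-methyl) | CC(C)(C)[Si](C)(C)OC[C@@]12CCC[C@]3(C)CO[C@H](C[C@@H](C)C1=O)[C@H]23
F9 | step 14 | 20-(tert-butyldimethylsilyloxy)-12,13,14,15,16-pentanorlabd-9(11)-en-19,6β-olide | CC(C)(C)[Si](C)(C)OC[C@@]12CCC[C@]3(C)C(=O)O[C@H](C[C@@H](C)C1=C)[C@H]23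
F10 | step 14 | 20-(tert-butyldimethylsilyloxy)-9α,11-epoxy-12,13,14,15,16-pentanorlabdan-19,6β-olide | CC(C)(C)[Si](C)(C)OC[C@@]12CCC[C@]3(C)C(=O)O[C@H](C[C@@H](C)[C@]14CO4)[C@H]23
F11 | step 14 | (furan-3-ylmethyl)magnesium chloride | Cl[Mg]Cc1ccoc1
F12 | step 16 | 20-(tert-butyldimethylsilyloxy)-9α-hydroxy-14,15-dinorlabd-13(16)-en-19,6β-olide | CC(C)(C)[Si](C)(C)OC[C@@]12CCC[C@]3(C)C(=O)O[C@H](C[C@@H](C)[C@]1(O)CCC=C)[C@H]23
F13 | step 16 | 20-(tert-butyldimethylsilyloxy)-9α,13-epoxy-16-iodo-14,15-dinorlabdan-19,6β-olide (both C13 epimers) | CC(C)(C)[Si](C)(C)OC[C@@]12CCC[C@]3(C)C(=O)O[C@H](C[C@@H](C)[C@]14CCC(CI)O4)[C@H]23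
F14 | step 16 | 20-(tert-butyldimethylsilyloxy)-9α,13-epoxy-14,15-dinorlabd-13(16)-en-19,6β-olide | CC(C)(C)[Si](C)(C)OC[C@@]12CCC[C@]3(C)C(=O)O[C@H](C[C@@H](C)[C@]14CCC(=C)O4)[C@H]23
F15 | step 16 | dichloroketene | ClC(Cl)=C=O
F16 | step 16 | spiro 14,14-dichlorocyclobutan-15-one on C13 of the 9α,13-epoxide (C13–C16–C15(=O)–C14Cl2 ring; both C13 epimers) | CC(C)(C)[Si](C)(C)OC[C@@]12CCC[C@]3(C)C(=O)O[C@H](C[C@@H](C)[C@]14CCC5(CC(=O)C5(Cl)Cl)O4)[C@H]23
F17 | step 16 | spiro cyclobutan-15-one on C13 of the 9α,13-epoxide (C13–C16–C15(=O)–C14 ring) | CC(C)(C)[Si](C)(C)OC[C@@]12CCC[C@]3(C)C(=O)O[C@H](C[C@@H](C)[C@]14CCC5(CC(=O)C5)O4)[C@H]23
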